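**Retrosynthetic overview**

1. The strategy rests on the ten-membered ring C1–C10 with its C1=C10 and C4=C5 olefins flanking C3–O. It maps onto a trans-fused decalin (ring A: C10, C1–C5; ring B: C5–C10) whose C5–C10 bond joins the sp3 ends of a ring A diene C1=C2–C3(OSiEt3)=C4.
2. Endgame: C3–OH from reagent-controlled reduction of the C3 enone, C15 ester by acylation, and the ten-membered ring by photochemical cleavage of C5–C10 in the silyl dienol ether 29.
3. Ring A handles: C4–C15 by aqueous Mukaiyama aldol with formaldehyde on the 1-en-3-one, C1=C2 by dehydrogenation of the C3 ketone.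
4. Ring B and lactone: lactone from a C7 allyl group and the C8 alcohol (ozonolysis, α-methylenation of the lactol, oxidation), C8–OH by dissolving-metal reduction, C7–C11 by enolate allylation, C6–OH and H5 by hydroboration of the 5-ene.
5. Ring order: ring B (purchased cyclohexanone), ring A (Robinson annulation, C10 set by a chiral-imine Michael addition), lactone ring, then the ten-membered ring by opening the ring A/ring B fusion bond.

Key step: step 20

Remarks: Germacrane/eudesmane numbering is used throughout. α/β mean below/above the decalin plane with the C10 methyl β. Compounds 1, 2, 4 and 22 are taken as purchased. The C4 configuration of 27 and 28 (drawn 4α) is inconsequential because C4 becomes sp2 in step 19.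

**Step 1**
Reactants: 1 7-methyl-1,4-dioxaspiro[4.5]decan-8-one (racemic); 2 (R)-1-phenylethylamine
Product: 3 N-[(R)-1-phenylethyl] imine of 1 (mixture at the methyl-bearing carbon and at C=N)
Conditions: toluene, 4 Å molecular sieves, reflux
Reagents that add atoms: none
Why: Condensation of a ketone with a primary amine gives the imine, whose secondary-enamine tautomer erases the methyl-bearing stereocentre so that the racemate converges in step 2.

**Step 2**
Reactants: 3 imine; 4 methyl vinyl ketone
Product: 6 (R)-7-methyl-7-(3-oxobutyl)-1,4-dioxaspiro[4.5]decan-8-one, via Michael-adduct imine 5 (not isolated)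
Conditions: THF, 40 °C; then 10% aq. AcOH, rt, brief
Reagents that add atoms: water, O
Why: Deracemising Michael addition of the more substituted secondary enamine through an aza-ene-like transition state, in which the enone approaches anti to the phenyl group of the (R)-auxiliary, should set the quaternary C10 with the methyl β, opposite to the sense known for the (S)-amine with 2-methylcyclohexanone.

**Step 3**
Reactants: 6 diketone
Product: 7 (R)-6,6-(ethylenedioxy)-4a-methyl-4,4a,5,6,7,8-hexahydronaphthalen-2(3H)-one (eudesmane numbering: 3-oxo-4-ene, C8 dioxolane, 10β-methyl)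
Conditions: NaOMe, MeOH, 60 °C
Reagents that add atoms: none
Why: Intramolecular aldol condensation of the methyl ketone onto the ring ketone completes the Robinson annulation and closes ring A, the dioxolane being stable to base.

**Step 4**
Reactants: 7 enone
Product: 9 3β-hydroxy-5-ene (C8 dioxolane, 10β-methyl), via deconjugated 5-en-3-one 8 (not isolated)
Conditions: KOtBu, t-BuOH/THF, rt; cold aq. AcOH quench; then NaBH4, MeOH, −20 °C
Reagents that add atoms: none
Why: Kinetic C4 protonation of the extended dienolate gives the β,γ-unsaturated ketone, and axial hydride delivery on the unhindered α face should give the equatorial 3β-alcohol (a temporary stereocentre, later oxidised).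

**Step 5**
Reactants: 9 homoallylic alcohol
Product: 10 3β-benzyloxy-5-ene
Conditions: NaH, BnBr, Bu4NI (cat.), THF/DMF, 0 °C to rt
Reagents that add atoms: benzyl bromide, BrCc1ccccc1
Why: Williamson etherification masks C3–OH with a group that is removed without an extra step in the dissolving-metal reduction of step 10.

**Step 6**
Reactants: 10 benzyl ether
Product: 12 3β-benzyloxy-6α-hydroxy-5αH decalin (C8 dioxolane), via C6 alkylborane 11 (not isolated)
Conditions: BH3·THF, 0 °C to rt; then NaOH, H2O2, 0 °C
Reagents that add atoms: borane–THF, B (boron of 11 only); hydrogen peroxide, OO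
Why: Hydroboration–oxidation places boron on the less substituted C6 and adds syn from the α face anti to the angular methyl, which should set H5 α (trans fusion) and the equatorial 6α-OH with retention on oxidation.

**Step 7**
Reactants: 12 alcohol
Product: 13 6α-tert-butyldimethylsilyl ether
Conditions: TBSOTf, 2,6-lutidine, CH2Cl2, −78 to 0 °C
Reagents that add atoms: tert-butyldimethylsilyl triflate, CC(C)(C)[Si](C)(C)OS(=O)(=O)C(F)(F)F
Why: Silylation of the hindered secondary alcohol with the silyl triflate gives an ether that is a poor leaving group in the enolate chemistry that follows.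

**Step 8**
Reactants: 13 ketal
Product: 14 3β-benzyloxy-6α-silyloxy-8-ketone
Conditions: PPTS (cat.), acetone/H2O, 55 °C
Reagents that add atoms: water, O
Why: Mild acid hydrolysis of the dioxolane frees the C8 ketone while the secondary silyl and benzyl ethers should survive.

**Step 9**
Reactants: 14 ketone
Product: 16 7β-allyl-8-ketone, via C7-epimeric allyl ketone mixture 15 (not isolated)
Conditions: LiN(iPr)2, THF, −78 °C; allyl bromide, DMPU, −78 to −30 °C; then K2CO3, MeOH, rt
Reagents that add atoms: allyl bromide, C=CCBr
Why: Kinetic enolate alkylation should occur at C7, because C9 is neopentyl and the 7-ene enolate is the favoured one in this trans-decalin, the equatorial C6–O bond being orthogonal to the enolate π system and so not prone to β-elimination; base equilibration then places the allyl group equatorial (7β).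

**Step 10**
Reactants: 16 allyl ketone
Product: 17 7β-allyl-6α-silyloxy-3β,8α-diol
Conditions: Li, NH3/THF, t-BuOH, −78 °C; NH4Cl
Reagents that add atoms: none
Why: Dissolving-metal reduction of the hindered ketone should give the thermodynamically favoured equatorial 8α-alcohol (hydride reagents would attack from the α face and give the axial 8β epimer), and it cleaves the benzyl ether in the same operation while the terminal olefin is inert.

**Step 11**
Reactants: 17 alkene diol
Product: 18 trans-fused 8α,12-lactol (anomer mixture) with free C3–OH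
Conditions: O3, CH2Cl2/MeOH, −78 °C; Me2S
Reagents that add atoms: ozone, [O-][O+]=O
Why: Ozonolysis of the terminal olefin gives the C12 aldehyde, which is captured by the trans-disposed equatorial C8 hydroxyl as the five-membered lactol, the only other nearby oxygen (C6) being silylated.

**Step 12**
Reactants: 18 lactol
Product: 19 11(13)-methylene lactol
Conditions: 37% aq. CH2O, pyrrolidine (cat.), EtCO2H (cat.), i-PrOH, 45 °C
Reagents that add atoms: formaldehyde, C=O
Why: Amine-catalysed Mannich condensation–elimination (α-methylenation of an aldehyde, reached through the ring-opened form of the lactol) installs C13 without strong base.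

**Step 13**
Reactants: 19 methylene lactol
Product: 20 3-oxo-6α-(tert-butyldimethylsilyloxy)-15-noreudesm-11(13)-en-8α,12-olide
Conditions: Dess–Martin periodinane (excess), NaHCO3, CH2Cl2, rt
Reagents that add atoms: none
Why: Dess–Martin oxidation converts the allylic lactol into the α-methylene lactone and the C3 carbinol into the ketone in one operation.

**Step 14**
Reactants: 20 silyl ether
Product: 21 6α-hydroxy-3-oxo-15-noreudesm-11(13)-en-8α,12-olide
Conditions: 48% aq. HF, MeCN, 0 °C to rt
Reagents that add atoms: none
Why: Acidic fluoride desilylation frees C6–OH under non-basic conditions, which avoid translactonisation to the 6,12-olide and conjugate addition to the methylene lactone.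

**Step 15**
Reactants: 21 alcohol; 22 (R)-2-methylbutanoic acid
Product: 24 6α-[(R)-2-methylbutanoyloxy]-3-oxo-15-noreudesm-11(13)-en-8α,12-olide, via mixed anhydride 23 (not isolated)
Conditions: 2,4,6-trichlorobenzoyl chloride, Et3N, THF, rt; then 21, DMAP, toluene, 0 °C to rt
Reagents that add atoms: 2,4,6-trichlorobenzoyl chloride, O=C(Cl)c1c(Cl)cc(Cl)cc1Cl (aroyl part of 23 only)
Why: Yamaguchi esterification acylates the hindered equatorial alcohol through the mixed anhydride under conditions that should not epimerise the α-stereocentre of the acid.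

**Step 16**
Reactants: 24 ketone
Product: 25 6α-acyloxy-3-oxo-15-noreudesma-1,11(13)-dien-8α,12-olide
Conditions: IBX, DMSO/fluorobenzene, 65 °C
Reagents that add atoms: none
Why: IBX dehydrogenation proceeds through the enol toward C2, the preferred enolisation direction of a trans-fused 3-ketone, and should give the 1-en-3-one without strong base.

**Step 17**
Reactants: 25 enone
Product: 27 15-hydroxy-3-oxo-6α-acyloxy-eudesma-1,11(13)-dien-8α,12-olide (4α-CH2OH), via trimethylsilyl dienol ether 26 (not isolated)
Conditions: TMSOTf, Et3N, CH2Cl2, −78 to 0 °C; then 37% aq. CH2O, Yb(OTf)3 (cat.), THF, rt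
Reagents that add atoms: trimethylsilyl triflate, C[Si](C)(C)OS(=O)(=O)C(F)(F)F (silyl group of 26 only); formaldehyde, C=O
Why: Soft enolisation can only occur at C4 (C10 is quaternary), and the lanthanide-triflate-catalysed aqueous Mukaiyama aldol of the resulting 2-silyloxydiene with formaldehyde forms the C4–C15 bond, the new C4 centre being erased in step 19.

**Step 18**
Reactants: 27 primary alcohol
Product: 28 15-(tert-butyldimethylsilyloxy) enone
Conditions: TBSCl, imidazole, CH2Cl2, 0 °C
Reagents that add atoms: tert-butyldimethylsilyl chloride, CC(C)(C)[Si](C)(C)Cl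
Why: Silylation of the primary alcohol blocks retro-aldol and dehydration and gives a poor leaving group next to the enol ether formed next.

**Step 19**
Reactants: 28 enone
Product: 29 trans-fused eudesmanolide silyl dienol ether (3-triethylsilyloxy-1,3-diene, 15-OTBS, 6α-acyloxy, 8α,12-olide)
Conditions: TESOTf, Et3N, CH2Cl2, −78 to 0 °C; Et3N-deactivated silica
Reagents that add atoms: triethylsilyl triflate, CC[Si](CC)(CC)OS(=O)(=O)C(F)(F)F
Why: Soft enolisation of the cross-conjugated ketone at its only enolisable position, the axial C4–H, gives the homoannular 3-silyloxy-1,3-diene.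

**Step 20**
Reactants: 29 silyl dienol ether
Product: 30 ten-membered trienol silyl ether (C1=C10 ring-trans, C2=C3 ring-cis, C4=C5 ring-trans)
Conditions: hν (medium-pressure mercury lamp, Pyrex filter, λ > 290 nm), degassed pentane/Et2O, −78 °C, partial conversion
Reagents that add atoms: none
Why: Direct excitation of the homoannular 3-silyloxy-1,3-diene triggers a photochemical six-electron electrocyclic ring opening that cleaves the C5–C10 σ bond in conrotatory fashion, the reaction type established for trans-fused hexalins. No ring is closed by bond formation: the ten-membered carbocycle C1–C10 is unveiled by scission of the bond shared by ring A and ring B, while C1–C10 and C4–C5 become double bonds. No stereocentre is created, and C6, C7 and C8, all equatorial on the ring B chair, are untouched. The step needs torquoselectivity and chromophore selectivity: because H5 (α) and the C10 methyl (β) are trans, conrotation swings C6 and C9 outward together, so both new olefins emerge ring-trans around a ring-cis C2=C3 enol ether, and Pyrex-filtered light excites the diene but not the α-methylene lactone or the esters. Low temperature and partial conversion limit secondary photochemistry of the triene and its thermal disrotatory reclosure, and the photolysate is carried cold into step 21.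

**Step 21**
Reactants: 30 trienol silyl ether
Product: 32 15-hydroxy-3-oxo-6-acyloxy-germacra-1(10)E,4E,11(13)-trien-8,12-olide, via 15-silyloxy dienone 31 (not isolated)
Conditions: HF·pyridine, pyridine, THF, −78 °C, then 0 °C
Reagents that add atoms: none
Why: Protodesilylation of the enol ether with kinetic protonation at C2 removes the central olefin before the triene can reclose and leaves the 1(10),4-dien-3-one, after which the primary silyl ether is cleaved on warming in the buffered medium.

**Step 22**
Reactants: 32 primary alcohol; 22 (R)-2-methylbutanoic acid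
Product: 33 3-oxo-6,15-bis[(R)-2-methylbutanoyloxy]-germacra-1(10)E,4E,11(13)-trien-8,12-olide
Conditions: EDC·HCl, DMAP (cat.), CH2Cl2, 0 °C
Reagents that add atoms: none
Why: Steglich-type carbodiimide esterification of the unhindered primary alcohol at low temperature, with little DMAP, should avoid epimerisation of the acid and allylic substitution of the resulting ester.

**Step 23**
Reactants: 33 enone
Product: 34 target, (3R,6R,7R,8S)-3-hydroxy-6,15-bis[(R)-2-methylbutanoyloxy]-germacra-1(10)E,4E,11(13)-trien-8,12-olide
Conditions: (S)-2-methyl-CBS-oxazaborolidine, catecholborane, toluene, −78 °C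
Reagents that add atoms: none
Why: Corey–Bakshi–Shibata reduction delivers hydride 1,2 under reagent control, with the α-branched alkenyl carbon C4 as the large and the C2 methylene as the small substituent, so the (S)-catalyst should give the 3R alcohol, as it gives (R)-1-phenylethanol from acetophenone.

**Compound list**

1 | 7-methyl-1,4-dioxaspiro[4.5]decan-8-one (racemic) | CC1CC2(CCC1=O)OCCO2 | starting material
2 | (R)-1-phenylethylamine | C[C@@H](N)c1ccccc1 | starting material
3 | N-[(R)-1-phenylethyl] imine of 1 | CC1CC2(CCC1=N[C@H](C)c1ccccc1)OCCO2 | intermediate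
4 | methyl vinyl ketone | CC(=O)C=C | starting material
5 | Michael-adduct imine | C[C@@]1(CCC(C)=O)CC2(CCC1=N[C@H](C)c1ccccc1)OCCO2 | intermediate (not isolated)
6 | (R)-7-methyl-7-(3-oxobutyl)-1,4-dioxaspiro[4.5]decan-8-one | C[C@@]1(CCC(C)=O)CC2(CCC1=O)OCCO2 | intermediate
7 | (R)-6,6-(ethylenedioxy)-4a-methyl-4,4a,5,6,7,8-hexahydronaphthalen-2(3H)-one | C[C@]12CCC(=O)C=C1CCC1(OCCO1)C2 | intermediate
8 | deconjugated 5-en-3-one | C[C@]12CCC(=O)CC1=CCC1(OCCO1)C2 | intermediate (not isolated)
9 | 3β-hydroxy-5-ene, C8 dioxolane | C[C@]12CC[C@H](O)CC1=CCC1(OCCO1)C2 | intermediate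
10 | 3β-benzyloxy-5-ene, C8 dioxolane | C[C@]12CC[C@H](OCc3ccccc3)CC1=CCC1(OCCO1)C2 | intermediate
11 | C6 alkylborane (5αH, 6α-boryl) | C[C@]12CC[C@H](OCc3ccccc3)C[C@@H]1[C@@H](B)CC1(OCCO1)C2 | intermediate (not isolated)
12 | 3β-benzyloxy-6α-hydroxy-5αH decalin, C8 dioxolane | C[C@]12CC[C@H](OCc3ccccc3)C[C@@H]1[C@@H](O)CC1(OCCO1)C2 | intermediate
13 | 6α-TBS ether of 12 | C[C@]12CC[C@H](OCc3ccccc3)C[C@@H]1[C@@H](O[Si](C)(C)C(C)(C)C)CC1(OCCO1)C2 | intermediate
14 | 3β-benzyloxy-6α-silyloxy-8-ketone | C[C@]12CC[C@H](OCc3ccccc3)C[C@@H]1[C@@H](O[Si](C)(C)C(C)(C)C)CC(=O)C2 | intermediate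
15 | C7-epimeric allyl ketone mixture | C[C@]12CC[C@H](OCc3ccccc3)C[C@@H]1[C@@H](O[Si](C)(C)C(C)(C)C)C(CC=C)C(=O)C2 | intermediate (not isolated)
16 | 7β-allyl-3β-benzyloxy-6α-silyloxy-8-ketone | C[C@]12CC[C@H](OCc3ccccc3)C[C@@H]1[C@@H](O[Si](C)(C)C(C)(C)C)[C@H](CC=C)C(=O)C2 | intermediate
17 | 7β-allyl-6α-silyloxy-3β,8α-diol | C[C@]12CC[C@H](O)C[C@@H]1[C@@H](O[Si](C)(C)C(C)(C)C)[C@H](CC=C)[C@@H](O)C2 | intermediate
18 | trans-fused 8α,12-lactol, 3β-OH, 6α-OTBS | C1C(O)O[C@H]2C[C@@]3(C)CC[C@H](O)C[C@@H]3[C@@H](O[Si](C)(C)C(C)(C)C)[C@H]12 | intermediate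
19 | 11(13)-methylene lactol | C=C1C(O)O[C@H]2C[C@@]3(C)CC[C@H](O)C[C@@H]3[C@@H](O[Si](C)(C)C(C)(C)C)[C@H]12 | intermediate
20 | 3-oxo-6α-(TBS-oxy)-15-noreudesm-11(13)-en-8α,12-olide | C=C1C(=O)O[C@H]2C[C@@]3(C)CCC(=O)C[C@@H]3[C@@H](O[Si](C)(C)C(C)(C)C)[C@H]12 | intermediate
21 | 6α-hydroxy-3-oxo-15-noreudesm-11(13)-en-8α,12-olide | C=C1C(=O)O[C@H]2C[C@@]3(C)CCC(=O)C[C@@H]3[C@@H](O)[C@H]12 | intermediate
22 | (R)-2-methylbutanoic acid | CC[C@@H](C)C(=O)O | starting material
23 | (R)-2-methylbutanoic 2,4,6-trichlorobenzoic anhydride | CC[C@@H](C)C(=O)OC(=O)c1c(Cl)cc(Cl)cc1Cl | intermediate (not isolated)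
24 | 6α-[(R)-2-methylbutanoyloxy]-3-oxo-15-noreudesm-11(13)-en-8α,12-olide | C=C1C(=O)O[C@H]2C[C@@]3(C)CCC(=O)C[C@@H]3[C@@H](OC(=O)[C@H](C)CC)[C@H]12 | intermediate
25 | 1-en-3-one of 24 | C=C1C(=O)O[C@H]2C[C@@]3(C)C=CC(=O)C[C@@H]3[C@@H](OC(=O)[C@H](C)CC)[C@H]12 | intermediate
26 | 3-(trimethylsilyloxy)-1,3-diene | C=C1C(=O)O[C@H]2C[C@@]3(C)C=CC(O[Si](C)(C)C)=C[C@@H]3[C@@H](OC(=O)[C@H](C)CC)[C@H]12 | intermediate (not isolated)
27 | 15-hydroxy-3-oxo-6α-acyloxy-eudesma-1,11(13)-dien-8α,12-olide (4α-CH2OH) | C=C1C(=O)O[C@H]2C[C@@]3(C)C=CC(=O)[C@@H](CO)[C@@H]3[C@@H](OC(=O)[C@H](C)CC)[C@H]12 | intermediate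
28 | 15-TBS ether of 27 | C=C1C(=O)O[C@H]2C[C@@]3(C)C=CC(=O)[C@@H](CO[Si](C)(C)C(C)(C)C)[C@@H]3[C@@H](OC(=O)[C@H](C)CC)[C@H]12 | intermediate
29 | trans-fused eudesmanolide silyl dienol ether (key-step precursor) | C=C1C(=O)O[C@H]2C[C@@]3(C)C=CC(O[Si](CC)(CC)CC)=C(CO[Si](C)(C)C(C)(C)C)[C@@H]3[C@@H](OC(=O)[C@H](C)CC)[C@H]12 | intermediate
30 | ten-membered trienol silyl ether (key-step product) | C=C1C(=O)O[C@H]2C/C(C)=C/C=C(O[Si](CC)(CC)CC)\C(CO[Si](C)(C)C(C)(C)C)=C\[C@@H](OC(=O)[C@H](C)CC)[C@H]12 | intermediate
31 | 15-(TBS-oxy)-3-oxo-germacra-1(10),4,11(13)-trienolide 6-ester | C=C1C(=O)O[C@H]2C/C(C)=C/CC(=O)/C(CO[Si](C)(C)C(C)(C)C)=C/[C@@H](OC(=O)[C@H](C)CC)[C@H]12 | intermediate (not isolated)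
32 | 15-hydroxy-3-oxo-germacra-1(10),4,11(13)-trienolide 6-ester | C=C1C(=O)O[C@H]2C/C(C)=C/CC(=O)/C(CO)=C/[C@@H](OC(=O)[C@H](C)CC)[C@H]12 | intermediate
33 | 3-oxo-6,15-bis[(R)-2-methylbutanoyloxy]-germacra-1(10),4,11(13)-trienolide | C=C1C(=O)O[C@H]2C/C(C)=C/CC(=O)/C(COC(=O)[C@H](C)CC)=C/[C@@H](OC(=O)[C@H](C)CC)[C@H]12 | intermediate
34 | CNP0164325.1 | C=C1C(=O)O[C@H]2C/C(C)=C/C[C@@H](O)/C(COC(=O)[C@H](C)CC)=C/[C@@H](OC(=O)[C@H](C)CC)[C@H]12 | target

**Step count and risks**

Total steps: 23. Longest linear sequence: 23 steps (1 to 34); 2, 4 and 22 enter as purchased reagents.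

Steps most likely to fail:

1. Step 20. The ring opening may stall at a photostationary mixture, the triene may undergo secondary photoreactions, or it may reclose thermally to a cis-fused hexalin before it is intercepted. The fallback builds the interception into the photolysis. It sets out from 28, which is converted with TMSOTf/Et3N into the more labile trimethylsilyl dienol ether F1. F1 is irradiated through Pyrex in Et2O/MeOH with a trace of pyridinium acetate at −40 °C. The ring-opened trimethylsilyl trienol ether F2, whose enol ether carbon C2 is unhindered, should be methanolysed as it forms, whereas the tetrasubstituted enol ether of F1 should react more slowly. This gives 31 directly, and any F1 that is solvolysed returns to 28 for recycling. The fallback comes back to the route at 32 after the fluoride treatment of step 21.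

2. Step 23. Reagent control may be overridden by the conformation of the ten-membered ring, giving poor facial selectivity, or hydride may add 1,4 with loss of the allylic ester. The fallback sets out from 33 and uses substrate control followed by correction. Luche reduction (NaBH4, CeCl3·7H2O, MeOH, −78 °C) gives the allylic alcohol. If the 3S epimer F3 predominates, it is inverted by a Mitsunobu reaction with chloroacetic acid (PPh3, DIAD) to the 3R chloroacetate F4. The chloroacetate is cleaved selectively with thiourea/NaHCO3 in EtOH, which leaves the two 2-methylbutanoates intact, and the fallback comes back to the route at 34.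

3. Step 9. Deprotonation may occur at C9 instead of C7, the ketone may be allylated twice, or the C6 silyloxy group may be lost by β-elimination during enolisation or equilibration. The fallback sets out from 14 and directs the alkylation with an activating group. Claisen formylation (HCO2Et, NaH, THF) at the thermodynamically preferred α-carbon gives the 7-hydroxymethylene ketone F5. C-allylation (allyl bromide, K2CO3, acetone) gives the 7-allyl-7-formyl ketone F6. Retro-Claisen deformylation with concurrent equilibration at C7 (K2CO3, MeOH/H2O) returns to the route at 16.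

**Further compounds**

F1 | step 20 | trimethylsilyl dienol ether analogue of 29 | C=C1C(=O)O[C@H]2C[C@@]3(C)C=CC(O[Si](C)(C)C)=C(CO[Si](C)(C)C(C)(C)C)[C@@H]3[C@@H](OC(=O)[C@H](C)CC)[C@H]12
F2 | step 20 | trimethylsilyl trienol ether analogue of 30 | C=C1C(=O)O[C@H]2C/C(C)=C/C=C(O[Si](C)(C)C)\C(CO[Si](C)(C)C(C)(C)C)=C\[C@@H](OC(=O)[C@H](C)CC)[C@H]12
F3 | step 23 | 3S epimer of 34 | C=C1C(=O)O[C@H]2C/C(C)=C/C[C@H](O)/C(COC(=O)[C@H](C)CC)=C/[C@@H](OC(=O)[C@H](C)CC)[C@H]12
F4 | step 23 | 3R chloroacetate of 34 | C=C1C(=O)O[C@H]2C/C(C)=C/C[C@@H](OC(=O)CCl)/C(COC(=O)[C@H](C)CC)=C/[C@@H](OC(=O)[C@H](C)CC)[C@H]12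
F5 | step 9 | 7-hydroxymethylene derivative of 14 | C[C@]12CC[C@H](OCc3ccccc3)C[C@@H]1[C@@H](O[Si](C)(C)C(C)(C)C)C(=CO)C(=O)C2
F6 | step 9 | 7-allyl-7-formyl derivative of 14 | C[C@]12CC[C@H](OCc3ccccc3)C[C@@H]1[C@@H](O[Si](C)(C)C(C)(C)C)C(CC=C)(C=O)C(=O)C2
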